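(All runs were generated by integration for an exercise; scatter was added.)

- 27.8 min is the number to carry: the loss half-life of free starting material between portions, read in the dawn run as the fall from 49.9% at 40.0 min to 38.9% at 50.0 min. That run has the initiator of the new flask, 100 µM.

the same everywhere: starting material 10 mM (in portions, 3)
- dusk: reagent 11 mM; initiator 140 µM; run made earlier; portions every 15 min
- noon: reagent 11 mM; initiator 220 µM; run made earlier; portions every 15 min
- dawn: reagent 5.5 mM; initiator 100 µM; run made earlier; portions every 15 min
- flask: reagent 11.0 mM; initiator 100 µM; the portions of starting material follow each other after 15 min, the first at the start; time 50 min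

| run | time / min | starting material / % | product / % |
|---|---|---|---|
| dusk | 8.00 | 26.1 | 6.4 |
| dusk | 15.0 | 21.0 | 11.1 |
| dusk | 20.0 | 44.5 | 18.1 |
| dusk | 30.0 | 32.1 | 28.9 |
| dusk | 40.0 | 44.7 | 44.7 |
| dusk | 50.0 | 33.8 | 55.4 |
| noon | 8.00 | 23.6 | 8.1 |
| noon | 15.0 | 18.1 | 13.9 |
| noon | 20.0 | 40.7 | 21.8 |
| noon | 30.0 | 27.3 | 34.0 |
| noon | 40.0 | 38.5 | 50.5 |
| noon | 50.0 | 27.7 | 62.4 |
| dawn | 4.00 | 29.3 | 3.1 |
| dawn | 12.0 | 24.3 | 7.9 |
| dawn | 25.0 | 40.7 | 21.4 |
| dawn | 40.0 | 49.9 | 39.8 |
| dawn | 50.0 | 38.9 | 50.5 |

(scatter of a reading: 0.3 percentage points)

- a reading or a percentage of product counts all its forms, free or not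
- a reading of starting material is of its free form alone

* amount of starting material in percent of the starting material charged, at 10 min, 25 min and 50 min

- Since each stretch between portions loses a fixed fraction per minute, a pseudo-first-order loss, the rate at 100 µM is 0.0249 /min, and a change of recipe enters as a factor on it.
- Initiator enters as a square root of c(initiator): from dawn to noon the factor on the half-life is 0.674, so the half-life becomes 18.8 min.
- Noon itself reads 18.3 min between 8.00 min and 15.0 min but 21.1 min between 40.0 min and 50.0 min, so against that expected half-life the rate stands at a factor of 1.03 in the first stretch and 0.891 in the second, one on each side of 1.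
- These readings assign no factor to reagent going from 5.5 mM to 11 mM, so the reckoning here takes that factor as 1.
- The flask is therefore reckoned as the dawn run, with the reagent factor as a small correction left open. Over the stretch since the last portion, the factor 1.03 would take 0.51 percentage points from the dawn reading at 50 min, and the factor 0.891 would add 2.1 points to it.
- My reckoning is 25.5% at 10 min, run back from the dawn reading at 12.0 min, then the dawn readings 40.7% at 25 min and 38.9% at 50 min.
- The forecast says 25.6%, 40.6% and 38.4%, on the ground that “reagent order is near zero”; at 50 min it stands lower than my reckoning by 0.5 points.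
- The flask gives 25.3%, 40.7% and 38.8%, which agrees with the forecast within the margin.

    initiator → 2 initiating radical (k = 5.04 × 10⁻⁶ /s)
    starting material + initiating radical → capped initiator + first chain carrier (k = 2.43 × 10⁶ /M/s)
    reagent + first chain carrier → product + second chain carrier (k = 56400 /M/s)
    starting material + second chain carrier → by-product + first chain carrier (k = 99300 /M/s)
    2 second chain carrier → ended chains (k = 3.00 × 10⁷ /M/s)
    starting material + product ⇌ idle adduct, settled at all times (K = 68.0 /M)

- Carried from 40.7% at 25 min with the half-life 27.8 min, the flask holds 35.9% at 30.0 min, and it stands at 35.6%. In this flask the step of starting material with second chain carrier has a half-life of 28 min at 29.2 min, far shorter than the 38 h of initiator, and second chain carrier reads 4.09 × 10⁻⁶ mM at 25.0 min and 4.07 × 10⁻⁶ mM at 50.0 min.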